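**Strategy.** The upper unit is a 4-aryl chroman: O1 sits on A-ring carbon C8a, ortho to C4a, whose benzylic C4 carries C8 of the epigallocatechin unit. This is the retron of an ortho-quinone methide (O1=C8a–C4a=C4). A one-pot cascade joins 8-lithiated benzyl-protected epigallocatechin to an O-Boc salicylaldehyde, unmasks the quinone methide and traps it with a chiral vinyl ether in an oxa-[4+2] cycloaddition that closes ring C by forming O1–C2 and C3–C4 and sets C4. The derived 4H-chromene is epoxidised anti to the C4 aryl and opened syn by an arylalane, which installs the C3 hydroxyl and the C2 aryl cis to each other; hydrogenolysis finishes.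

Key step: step 6

Numbering: unprimed chroman numbers are used for the upper unit (rings A, C, B) and primed numbers for the epigallocatechin unit; the target is (2R,3R,4R) in the upper unit (2,3-cis, 3,4-trans) and (2'R,3'R) in the lower unit.

Remark: the facial sense of the (1S,2R)-2-phenylcyclohexyl auxiliary is assigned from an s-trans/endo shielding model; if the opposite sense were found, the antipodal auxiliary (equally available) would be used without any other change.

**Step 1**
Reactants: 1 (−)-epigallocatechin; 2 benzyl bromide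
Product: 3 hexa-O-benzyl-(−)-epigallocatechin (all five phenols and the C3' hydroxyl benzylated; 2'R,3'R)
Conditions: NaH (6.6 equiv), BnBr (6.6 equiv), n-Bu4NI (cat.), DMF, −20 °C → rt, argon
Reagents that add atoms: benzyl bromide 2, BrCc1ccccc1
Why: Exhaustive Williamson etherification should cap the five phenoxides first and then the secondary alkoxide, and no stereocentre is touched.

**Step 2**
Reactants: 3 hexa-O-benzyl-epigallocatechin; 4 N-bromosuccinimide
Product: 5 8'-bromo-hexa-O-benzyl-epigallocatechin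
Conditions: NBS (1.0 equiv), CH2Cl2, −78 °C → rt
Reagents that add atoms: N-bromosuccinimide 4, O=C1CCC(=O)N1Br
Why: Electrophilic aromatic bromination of a 5,7-dialkoxyflavan should go to C8', the position between the ring oxygen and the 7-alkoxy group that is known to react first, and one equivalent at low temperature should spare C6' and the tris(benzyloxy)phenyl ring.

**Step 3**
Reactants: 6 2,4,6-trihydroxybenzaldehyde; 2 benzyl bromide
Product: 7 2,4-bis(benzyloxy)-6-hydroxybenzaldehyde
Conditions: BnBr (2.05 equiv), K2CO3 (2.0 equiv), DMF, 0 °C → rt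
Reagents that add atoms: benzyl bromide 2, BrCc1ccccc1
Why: Williamson etherification should stop at the dibenzyl ether because the last hydroxyl is hydrogen-bonded to the formyl group and is the least nucleophilic.

**Step 4**
Reactants: 7 2,4-bis(benzyloxy)-6-hydroxybenzaldehyde; 8 di-tert-butyl dicarbonate
Product: 9 tert-butyl 3,5-bis(benzyloxy)-2-formylphenyl carbonate
Conditions: Boc2O (1.2 equiv), i-Pr2NEt, DMAP (cat.), THF, 0 °C → rt
Reagents that add atoms: di-tert-butyl dicarbonate 8, CC(C)(C)OC(=O)OC(=O)OC(C)(C)C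
Why: DMAP-catalysed O-acylation of the phenol should give the aryl carbonate that later serves as the internal leaving-group relay.

**Step 5**
Reactants: 10 (1S,2R)-trans-2-phenylcyclohexan-1-ol; 11 ethyl vinyl ether
Product: 12 (1S,2R)-2-phenylcyclohexyl vinyl ether
Conditions: Hg(OAc)2 (cat.), ethyl vinyl ether (solvent), reflux
Reagents that add atoms: ethyl vinyl ether 11, C=COCC
Why: Metal-catalysed transfer vinylation (transetherification) exchanges the alkoxy group without touching the carbinol C–O bond, so both auxiliary stereocentres are retained.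

**Step 6**
Reactants: 5 8'-bromo-hexa-O-benzyl-epigallocatechin; 9 tert-butyl 3,5-bis(benzyloxy)-2-formylphenyl carbonate; 12 (1S,2R)-2-phenylcyclohexyl vinyl ether
Product: 16 (2R,4R)-2-alkoxy-4-aryl chroman cycloadduct (2,4-cis; alkoxy = auxiliary; aryl = protected epigallocatechin-8'-yl), via aryllithium 13 (not isolated), via lithium phenoxide carbonate 14 (not isolated), via ortho-quinone methide 15 (not isolated)
Conditions: t-BuLi (2.0 equiv), THF, −78 °C; then 9, −78 °C; then 12 (3 equiv), MgBr2·OEt2 (1.2 equiv), −78 °C → rt; H2O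
Reagents that add atoms: none
Why: Bromine–lithium exchange gives aryllithium 13, which adds to the formyl group of 9; the new alkoxide takes the Boc group from the neighbouring phenol oxygen, and magnesium-assisted β-elimination of tert-butyl carbonate from phenoxide 14 unmasks ortho-quinone methide 15, which enol ether 12 captures in an inverse-electron-demand oxa-Diels–Alder reaction. The closest known reaction type is the organometallic-triggered ortho-quinone methide cascade of O-Boc salicylaldehydes with chiral vinyl ethers. Ring C closes in a concerted, asynchronous [4+2] mode (four atoms O1=C8a–C4a=C4 from 15, two from 12): the nucleophilic CH2 terminus of 12 bonds to the methide carbon (C3–C4) and the quinone methide oxygen closes onto the alkoxy-bearing carbon (O1–C2), so the regiochemistry follows from the polarity of both partners. C4 (R) is controlled by the auxiliary: in the endo transition state the quinone methide lies over the alkoxy group, the phenyl ring of the (1S,2R)-2-phenylcyclohexyl residue blocks one face of the s-trans vinyl ether, and bonding on the open face places C3 on the required face of C4; C2 (R, erased in step 7) follows from the endo orientation, alkoxy cis to the C4 aryl. The step needs the quinone methide to react as the E isomer (C4 aryl pointing away from the heterodiene), which should hold because the E and Z forms interconvert through the zwitterionic diarylmethyl cation–phenoxide form and an aryl group turned inward would block the s-cis heterodiene. It also needs 13 to attack the formyl group and not the carbonate, which the far higher electrophilicity of the aldehyde secures.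

**Step 7**
Reactants: 16 (2R,4R)-2-alkoxy-4-aryl chroman cycloadduct
Product: 17 (4R)-5,7-bis(benzyloxy)-4-aryl-4H-chromene (aryl = protected epigallocatechin-8'-yl)
Conditions: TMSOTf (1.5 equiv), i-Pr2NEt (2 equiv), CH2Cl2, −20 °C → rt
Reagents that add atoms: none
Why: In this silyl-triflate-mediated acetal-to-enol-ether elimination the silyl triflate should ionise the exocyclic C2–O bond to the chroman-2-yl oxocarbenium ion and the hindered amine should remove a C3 proton, which releases the auxiliary, erases C2 and leaves C4 untouched.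

**Step 8**
Reactants: 17 (4R)-4-aryl-4H-chromene; 18 dimethyldioxirane; 19 4-(benzyloxy)phenylmagnesium bromide
Product: 22 nona-O-benzyl dimer (2R,3R,4R) with the free C3 hydroxyl, via epoxide 20 (not isolated), via triarylalane 21 (not isolated)
Conditions: DMDO (1.2 equiv, acetone solution), CH2Cl2, −40 → 0 °C; evaporate cold; then (4-BnOC6H4)3Al [from 19 (3 equiv) and AlCl3 (1 equiv), THF, solvent changed to toluene], toluene/CH2Cl2, −78 → 0 °C; aq. potassium sodium tartrate
Reagents that add atoms: dimethyldioxirane 18, CC1(C)OO1; tris[4-(benzyloxy)phenyl]alane 21 (made from 19 and AlCl3), [Al](c1ccc(OCc2ccccc2)cc1)(c1ccc(OCc2ccccc2)cc1)c1ccc(OCc2ccccc2)cc1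
Why: Enol ether epoxidation should occur on the face of C2=C3 opposite the pseudo-axial C4 aryl and so fix C3 (R), and the Lewis-acidic alane should then bind the oxirane oxygen, open the C2–O bond to an oxocarbenium–aluminate ion pair and deliver an aryl group to C2 on the face of the departing oxygen (syn-selective organoalane opening as known for glycal epoxides), which is also the face remote from the C4 aryl and sets C2 (R) cis to the new hydroxyl.

**Step 9**
Reactants: 22 nona-O-benzyl dimer
Product: 23 epiafzelechin-(4β→8)-epigallocatechin (CNP0290824.1)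
Conditions: H2 (1 atm), Pd(OH)2/C, THF/MeOH (1:1), rt
Reagents that add atoms: none
Why: Catalytic hydrogenolysis should cleave all nine benzyl ethers under neutral conditions that leave the cyclic benzylic ethers, the interflavan bond and all five stereocentres intact.

**Compound list**
1 | (−)-epigallocatechin, (2R,3R)-2-(3,4,5-trihydroxyphenyl)chromane-3,5,7-triol | c1c(O)cc(O)c2c1O[C@H](c1cc(O)c(O)c(O)c1)[C@H](O)C2 | starting material
2 | benzyl bromide | BrCc1ccccc1 | starting material
3 | (2R,3R)-3,5,7-tris(benzyloxy)-2-[3,4,5-tris(benzyloxy)phenyl]chromane | c1c(OCc3ccccc3)cc(OCc3ccccc3)c2c1O[C@H](c1cc(OCc3ccccc3)c(OCc3ccccc3)c(OCc3ccccc3)c1)[C@H](OCc1ccccc1)C2 | intermediate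
4 | N-bromosuccinimide | O=C1CCC(=O)N1Br | starting material
5 | (2R,3R)-8-bromo-3,5,7-tris(benzyloxy)-2-[3,4,5-tris(benzyloxy)phenyl]chromane | Brc1c(OCc3ccccc3)cc(OCc3ccccc3)c2c1O[C@H](c1cc(OCc3ccccc3)c(OCc3ccccc3)c(OCc3ccccc3)c1)[C@H](OCc1ccccc1)C2 | intermediate
6 | 2,4,6-trihydroxybenzaldehyde | O=Cc1c(O)cc(O)cc1O | starting material
7 | 2,4-bis(benzyloxy)-6-hydroxybenzaldehyde | O=Cc1c(O)cc(OCc2ccccc2)cc1OCc1ccccc1 | intermediate
8 | di-tert-butyl dicarbonate | CC(C)(C)OC(=O)OC(=O)OC(C)(C)C | starting material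
9 | tert-butyl 3,5-bis(benzyloxy)-2-formylphenyl carbonate | O=Cc1c(OC(=O)OC(C)(C)C)cc(OCc2ccccc2)cc1OCc1ccccc1 | intermediate
10 | (1S,2R)-trans-2-phenylcyclohexan-1-ol | O[C@H]1CCCC[C@@H]1c1ccccc1 | starting material
11 | ethyl vinyl ether | C=COCC | starting material
12 | (1S,2R)-2-phenylcyclohexyl vinyl ether | C=CO[C@H]1CCCC[C@@H]1c1ccccc1 | intermediate
13 | 8-lithio derivative of 3 (aryllithium) | [Li]c1c(OCc3ccccc3)cc(OCc3ccccc3)c2c1O[C@H](c1cc(OCc3ccccc3)c(OCc3ccccc3)c(OCc3ccccc3)c1)[C@H](OCc1ccccc1)C2 | intermediate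
14 | lithium 3,5-bis(benzyloxy)-2-[(tert-butoxycarbonyloxy)(flavan-8-yl)methyl]phenoxide, both carbinol epimers | [Li+].[O-]c1cc(OCc2ccccc2)cc(OCc2ccccc2)c1C(OC(=O)OC(C)(C)C)c1c(OCc2ccccc2)cc(OCc2ccccc2)c2c1O[C@H](c1cc(OCc3ccccc3)c(OCc3ccccc3)c(OCc3ccccc3)c1)[C@H](OCc1ccccc1)C2 | intermediate
15 | (E)-3,5-bis(benzyloxy)-6-[(flavan-8-yl)methylidene]cyclohexa-2,4-dien-1-one (ortho-quinone methide) | O=C1C=C(OCc2ccccc2)C=C(OCc2ccccc2)/C1=C\c1c(OCc2ccccc2)cc(OCc2ccccc2)c2c1O[C@H](c1cc(OCc3ccccc3)c(OCc3ccccc3)c(OCc3ccccc3)c1)[C@H](OCc1ccccc1)C2 | intermediate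
16 | (2R,4R)-5,7-bis(benzyloxy)-2-[(1S,2R)-2-phenylcyclohexyloxy]-4-[(2R,3R)-3,5,7-tris(benzyloxy)-2-(3,4,5-tris(benzyloxy)phenyl)chroman-8-yl]chromane | [C@@H]1(O[C@H]2CCCC[C@@H]2c2ccccc2)Oc2cc(OCc3ccccc3)cc(OCc3ccccc3)c2[C@H](c2c(OCc3ccccc3)cc(OCc3ccccc3)c3c2O[C@H](c2cc(OCc4ccccc4)c(OCc4ccccc4)c(OCc4ccccc4)c2)[C@H](OCc2ccccc2)C3)C1 | intermediate
17 | (4R)-5,7-bis(benzyloxy)-4-[(2R,3R)-3,5,7-tris(benzyloxy)-2-(3,4,5-tris(benzyloxy)phenyl)chroman-8-yl]-4H-chromene | O1c2cc(OCc3ccccc3)cc(OCc3ccccc3)c2[C@H](c2c(OCc3ccccc3)cc(OCc3ccccc3)c3c2O[C@H](c2cc(OCc4ccccc4)c(OCc4ccccc4)c(OCc4ccccc4)c2)[C@H](OCc2ccccc2)C3)C=C1 | intermediate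
18 | dimethyldioxirane (acetone solution, freshly made from acetone and KHSO5) | CC1(C)OO1 | starting material
19 | 4-(benzyloxy)phenylmagnesium bromide (THF solution) | Br[Mg]c1ccc(OCc2ccccc2)cc1 | starting material
20 | (2S,3R,4R)-2,3-epoxide of 17, oxirane on the face anti to the C4 aryl | O1[C@H]2Oc3cc(OCc4ccccc4)cc(OCc4ccccc4)c3[C@H](c3c(OCc4ccccc4)cc(OCc4ccccc4)c4c3O[C@H](c3cc(OCc5ccccc5)c(OCc5ccccc5)c(OCc5ccccc5)c3)[C@H](OCc3ccccc3)C4)[C@H]21 | intermediate
21 | tris[4-(benzyloxy)phenyl]alane | [Al](c1ccc(OCc2ccccc2)cc1)(c1ccc(OCc2ccccc2)cc1)c1ccc(OCc2ccccc2)cc1 | intermediate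
22 | (2R,3R,4R)-5,7-bis(benzyloxy)-2-[4-(benzyloxy)phenyl]-4-[(2R,3R)-3,5,7-tris(benzyloxy)-2-(3,4,5-tris(benzyloxy)phenyl)chroman-8-yl]chroman-3-ol | O(Cc1ccccc1)c1ccc([C@H]2Oc3cc(OCc4ccccc4)cc(OCc4ccccc4)c3[C@H](c3c(OCc4ccccc4)cc(OCc4ccccc4)c4c3O[C@H](c3cc(OCc5ccccc5)c(OCc5ccccc5)c(OCc5ccccc5)c3)[C@H](OCc3ccccc3)C4)[C@H]2O)cc1 | intermediate
23 | epiafzelechin-(4β→8)-epigallocatechin, CNP0290824.1 | Oc1ccc([C@H]2Oc3cc(O)cc(O)c3[C@H](c3c(O)cc(O)c4c3O[C@H](c3cc(O)c(O)c(O)c3)[C@H](O)C4)[C@H]2O)cc1 | target

**Totals**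
Total step count: 9. Longest linear sequence: 6 steps (steps 1, 2, 6, 7, 8, 9).

**Steps most likely to fail**

Step 6. The cascade may stall at a tetra-ortho-substituted benzhydryl centre (slow Boc transfer or elimination). The strongly stabilised methide may be intercepted by tert-butoxide before the enol ether adds. Facial selectivity at C4 may be eroded if the lower unit exerts a mismatched bias. Fallback: set out from 5 and 7. Aldehyde 7 is converted into its sodium phenoxide (NaH, THF) and treated at −78 °C with aryllithium 13 made from 5, which should give the isolable ortho-hydroxybenzhydrol F1. F1 is then heated with 12 in toluene at 80–100 °C, where thermal dehydration generates 15 without any organometallic or alkoxide present and the cycloaddition should give 16, at which point the route is rejoined. C4 epimers, if formed, are diastereomers because the lower unit is enantiopure, and can be separated at this stage.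

Step 8. The oxirane may rearrange by hydride shift to the chroman-3-one (Meinwald rearrangement) faster than the aryl group is transferred, or the aryl group may be delivered without face control. Fallback: set out from 17. Epoxidation with dimethyldioxirane in CH2Cl2/MeOH should open 20 in situ to the methyl acetal F2 (3-hydroxy-2-methoxychroman, C2 anomers), and the C3 hydroxyl is then benzylated (NaH, BnBr) to F3. BF3·OEt2 should ionise the acetal of F3 to the chroman-2-yl oxocarbenium ion, which bis[4-(benzyloxy)phenyl]zinc F4 (from 19 and ZnCl2) should attack on the face remote from the C4 aryl, giving the deca-O-benzyl dimer F5 with the 2,3-cis arrangement. Hydrogenolysis of F5 under the conditions of step 9 returns to the route at 23.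

Step 7. Ionisation may take the endocyclic instead of the exocyclic C–O bond and open ring C, or the Lewis acid may attack the acid-sensitive benzylic ether of the lower unit. Fallback: set out from 16. Mild aqueous acid (PPTS, THF/H2O) should hydrolyse the acetal to the lactol F6 (2-hydroxychroman, C2 anomers) and return the auxiliary alcohol. Dehydration of F6 with MsCl and Et3N (CH2Cl2, 0 °C → rt), by sulfonylation of the anomeric hydroxyl and base-induced elimination as used to make glycals from lactols, should give 17, where the route is rejoined.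

**Further compounds**
F1 | step 6 | 3,5-bis(benzyloxy)-2-[hydroxy(flavan-8-yl)methyl]phenol, both carbinol epimers | Oc1cc(OCc2ccccc2)cc(OCc2ccccc2)c1C(O)c1c(OCc2ccccc2)cc(OCc2ccccc2)c2c1O[C@H](c1cc(OCc3ccccc3)c(OCc3ccccc3)c(OCc3ccccc3)c1)[C@H](OCc1ccccc1)C2
F2 | step 8 | (3R,4R)-5,7-bis(benzyloxy)-2-methoxy-4-(flavan-8-yl)chroman-3-ol, C2 anomers | COC1Oc2cc(OCc3ccccc3)cc(OCc3ccccc3)c2[C@H](c2c(OCc3ccccc3)cc(OCc3ccccc3)c3c2O[C@H](c2cc(OCc4ccccc4)c(OCc4ccccc4)c(OCc4ccccc4)c2)[C@H](OCc2ccccc2)C3)[C@H]1O
F3 | step 8 | (3R,4R)-3,5,7-tris(benzyloxy)-2-methoxy-4-(flavan-8-yl)chromane, C2 anomers | COC1Oc2cc(OCc3ccccc3)cc(OCc3ccccc3)c2[C@H](c2c(OCc3ccccc3)cc(OCc3ccccc3)c3c2O[C@H](c2cc(OCc4ccccc4)c(OCc4ccccc4)c(OCc4ccccc4)c2)[C@H](OCc2ccccc2)C3)[C@H]1OCc1ccccc1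
F4 | step 8 | bis[4-(benzyloxy)phenyl]zinc | [Zn](c1ccc(OCc2ccccc2)cc1)c1ccc(OCc2ccccc2)cc1
F5 | step 8 | (2R,3R,4R)-3,5,7-tris(benzyloxy)-2-[4-(benzyloxy)phenyl]-4-(flavan-8-yl)chromane (deca-O-benzyl dimer) | O(Cc1ccccc1)c1ccc([C@H]2Oc3cc(OCc4ccccc4)cc(OCc4ccccc4)c3[C@H](c3c(OCc4ccccc4)cc(OCc4ccccc4)c4c3O[C@H](c3cc(OCc5ccccc5)c(OCc5ccccc5)c(OCc5ccccc5)c3)[C@H](OCc3ccccc3)C4)[C@H]2OCc2ccccc2)cc1
F6 | step 7 | (4R)-5,7-bis(benzyloxy)-4-(flavan-8-yl)chroman-2-ol, C2 anomers | OC1Oc2cc(OCc3ccccc3)cc(OCc3ccccc3)c2[C@H](c2c(OCc3ccccc3)cc(OCc3ccccc3)c3c2O[C@H](c2cc(OCc4ccccc4)c(OCc4ccccc4)c(OCc4ccccc4)c2)[C@H](OCc2ccccc2)C3)C1
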